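**Assumption:** the target has no stereocentre and no stereogenic double bond (the prenyl alkene carries two identical methyl groups), so it is achiral and is made exactly as drawn; no stereocontrol is needed.

## Retrosynthetic overview

1. Target 12 ⇒ both quinone C–OMe bonds are cut last: dichloroquinone 9 plus methanol (amine-relay double methoxy-dechlorination).
2. 9 ⇒ quinone–indole C3 bond: mono-indolyl dichloroquinone 7 plus 7-prenylindole 3 (conjugate addition, re-oxidation).
3. 7 ⇒ 2,5-dichloro-1,4-benzoquinone 4 plus indole 5; the 2,5-dichloro pattern forces the two indoles para to each other.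
4. 3 ⇒ 7-bromoindole 1 plus prenylstannane 2 (Stille coupling).
5. No ring is built: both indole rings and the six-membered quinone ring are bought intact. Order of assembly: indole onto the quinone, then prenylindole, then the two C–O bonds.

## Route

**Step 1**
Reactants: 1 7-bromo-1H-indole; 2 tributyl(3-methylbut-2-en-1-yl)stannane
Product: 3 7-(3-methylbut-2-en-1-yl)-1H-indole
Conditions: Pd(PPh3)4 (5 mol %), DMF, 100 °C, 16 h
Reagents that add atoms: none
Why: Stille cross-coupling, in which zerovalent palladium inserts into the C7–Br bond, the allylstannane transmetalates and reductive elimination from the aryl(η3-prenyl)palladium intermediate takes place at the unsubstituted CH2 end to give the linear prenyl arene with the free N–H tolerated; no stereocentre is formed.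

**Step 2**
Reactants: 4 2,5-dichloro-1,4-benzoquinone; 5 1H-indole
Product: 7 2,5-dichloro-3-(1H-indol-3-yl)cyclohexa-2,5-diene-1,4-dione, via hydroquinone 6 (not isolated)
Conditions: conc. HCl (0.3 equiv), THF, 23 °C, 12 h; then DDQ (1.0 equiv), 23 °C, 30 min
Reagents that add atoms: none
Why: Acid-promoted Michael addition of indole C3 to an unsubstituted C–H carbon of the chloroquinone (Möhlau–Redlich-type indolylation) gives, after tautomerisation, hydroquinone 6, which cannot accept a second indole and is dehydrogenated by DDQ to the quinone; no stereocentre is formed.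

**Step 3**
Reactants: 7 2,5-dichloro-3-(1H-indol-3-yl)cyclohexa-2,5-diene-1,4-dione; 3 7-(3-methylbut-2-en-1-yl)-1H-indole
Product: 9 2,5-dichloro-3-(1H-indol-3-yl)-6-[7-(3-methylbut-2-en-1-yl)-1H-indol-3-yl]cyclohexa-2,5-diene-1,4-dione, via hydroquinone 8 (not isolated)
Conditions: AcOH, 50 °C, 12 h; then DDQ (1.0 equiv), THF, 0 °C, 15 min
Reagents that add atoms: none
Why: The same conjugate addition and re-oxidation sequence, in which the indolyl group of 7 deactivates the carbonyl it is conjugated to so that the other carbonyl steers C3 of 3 to the only remaining C–H carbon (para to the first indolyl), the weak acid AcOH spares the prenyl alkene, and one equivalent of DDQ at 0 °C oxidises hydroquinone 8 much faster than the allylic CH2; no stereocentre is formed.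

**Step 4**
Reactants: 9 2,5-dichloro-3-(1H-indol-3-yl)-6-[7-(3-methylbut-2-en-1-yl)-1H-indol-3-yl]cyclohexa-2,5-diene-1,4-dione
Product: 12 2,5-dimethoxy-3-(1H-indol-3-yl)-6-[7-(3-methylbut-2-en-1-yl)-1H-indol-3-yl]cyclohexa-2,5-diene-1,4-dione, via chloro-methoxy quinone 10 (not isolated), via regioisomeric chloro-methoxy quinone 11 (not isolated)
Conditions: DABCO (3.0 equiv), dry MeOH/MeCN 1:1, 4 Å MS, 50 °C, Ar, 12 h
Reagents that add atoms: methanol, CO
Why: Proposed new method: an amine-relay (nucleophilic-catalysis) double vinylic substitution in which DABCO, a strong neutral nucleophile and good leaving group that the quinone cannot dehydrogenate, adds to each C–Cl carbon (β to a quinone carbonyl) and expels chloride to give a cationic quinonyl-ammonium (vinylogous acyl-ammonium) far more electrophilic than the indole-deactivated chloroquinone, so that neutral methanol, helped by a second DABCO as general base, adds at the same carbon and releases DABCO, forming both C–O bonds without alkoxide and hence without deprotonating the indole N–H groups or cleaving the product's vinylogous ester; the closest known reaction type is the DABCO-catalysed SNAr alkoxylation of chloro-azines (and acyl-ammonium catalysis of acid chlorides), not yet shown on a tetrasubstituted halo-quinone; no stereocentre is formed.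

## Compound list

1 | 7-bromo-1H-indole | Brc1cccc2cc[nH]c12 | starting material
2 | tributyl(3-methylbut-2-en-1-yl)stannane | CCCC[Sn](CCCC)(CCCC)CC=C(C)C | starting material
3 | 7-(3-methylbut-2-en-1-yl)-1H-indole | CC(C)=CCc1cccc2cc[nH]c12 | intermediate
4 | 2,5-dichloro-1,4-benzoquinone | O=C1C=C(Cl)C(=O)C=C1Cl | starting material
5 | 1H-indole | c1ccc2[nH]ccc2c1 | starting material
6 | 2,5-dichloro-3-(1H-indol-3-yl)benzene-1,4-diol | Oc1cc(Cl)c(O)c(-c2c[nH]c3ccccc23)c1Cl | intermediate
7 | 2,5-dichloro-3-(1H-indol-3-yl)cyclohexa-2,5-diene-1,4-dione | O=C1C=C(Cl)C(=O)C(c2c[nH]c3ccccc23)=C1Cl | intermediate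
8 | 2,5-dichloro-3-(1H-indol-3-yl)-6-[7-(3-methylbut-2-en-1-yl)-1H-indol-3-yl]benzene-1,4-diol | Oc1c(Cl)c(-c2c[nH]c3ccccc23)c(O)c(Cl)c1-c1c[nH]c2c(CC=C(C)C)cccc12 | intermediate
9 | 2,5-dichloro-3-(1H-indol-3-yl)-6-[7-(3-methylbut-2-en-1-yl)-1H-indol-3-yl]cyclohexa-2,5-diene-1,4-dione | O=C1C(Cl)=C(c2c[nH]c3ccccc23)C(=O)C(Cl)=C1c1c[nH]c2c(CC=C(C)C)cccc12 | intermediate
10 | 2-chloro-5-methoxy-6-(1H-indol-3-yl)-3-[7-(3-methylbut-2-en-1-yl)-1H-indol-3-yl]cyclohexa-2,5-diene-1,4-dione | COC1=C(c2c[nH]c3ccccc23)C(=O)C(Cl)=C(c2c[nH]c3c(CC=C(C)C)cccc23)C1=O | intermediate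
11 | 2-chloro-5-methoxy-3-(1H-indol-3-yl)-6-[7-(3-methylbut-2-en-1-yl)-1H-indol-3-yl]cyclohexa-2,5-diene-1,4-dione | COC1=C(c2c[nH]c3c(CC=C(C)C)cccc23)C(=O)C(Cl)=C(c2c[nH]c3ccccc23)C1=O | intermediate
12 | 2,5-dimethoxy-3-(1H-indol-3-yl)-6-[7-(3-methylbut-2-en-1-yl)-1H-indol-3-yl]cyclohexa-2,5-diene-1,4-dione | COC1=C(c2c[nH]c3ccccc23)C(=O)C(OC)=C(c2c[nH]c3c(CC=C(C)C)cccc23)C1=O | target

## Step count and risk

Total step count: 4. Longest linear sequence: 3 steps (1 → 3 → 9 → 12, or 4 → 7 → 9 → 12).

**Step 4 (the proposed new step; highest risk).** DABCO may fail to add to the hindered, doubly indole-deactivated C–Cl carbons, the reaction may stall at 10 or 11, or traces of water may give hydroxyquinones. The fallback uses known chemistry, sets out from 9 and comes back at 12. Compound 9 is hydrolysed with NaOH in MeOH/H2O at reflux, the established conversion of dichloro-bis(indolyl)quinones into dihydroxyquinones, and acidified to give 2,5-dihydroxy-3-(1H-indol-3-yl)-6-[7-(3-methylbut-2-en-1-yl)-1H-indol-3-yl]cyclohexa-2,5-diene-1,4-dione F1. The two acidic vinylogous-acid OH groups are then O-methylated with TMSCHN2 in MeOH/toluene at 0 °C to give 12. The C–O bonds are thus made by O-alkylation of the hydroxyquinone instead of substitution by methanol, at the cost of one extra step.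

**Step 3.** Acid-mediated addition to the already donor-substituted quinone 7 may be slow, redox exchange between 8 and 7 can stall conversion, and the prenyl group is exposed to acid and DDQ. The fallback sets out from 5 (with 3 as the second partner) and comes back at 9. Indole 5 is treated with bought chloranil (O=C1C(Cl)=C(Cl)C(=O)C(Cl)=C1Cl) and Cs2CO3 in MeCN at 23 °C, which by addition–elimination gives 2,3,5-trichloro-6-(1H-indol-3-yl)cyclohexa-2,5-diene-1,4-dione F2. F2 and 3 with Cs2CO3 in MeCN then give 9 directly, the second indole displacing the chloride para to the first indolyl group for the same electronic and steric reasons as in step 3. This base-mediated substitution needs neither acid nor oxidant, so the prenyl group is never at risk.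

**Step 1.** The coupling may give some branched (reverse-prenyl) regioisomer or isomerised alkene that is hard to separate from 3. The fallback sets out from 1 and comes back at 3, with the roles of nucleophile and electrophile reversed. Miyaura borylation of 1 (B2pin2, Pd(dppf)Cl2, KOAc, dioxane, 90 °C) gives 7-(4,4,5,5-tetramethyl-1,3,2-dioxaborolan-2-yl)-1H-indole F3. F3 is then coupled with prenyl bromide (Pd(PPh3)4, K2CO3, THF/H2O, 60 °C); the aryl group is transferred to the CH2 end of the η3-prenyl palladium electrophile, giving linear 3.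

## Further compounds

F1 | step 4 | 2,5-dihydroxy-3-(1H-indol-3-yl)-6-[7-(3-methylbut-2-en-1-yl)-1H-indol-3-yl]cyclohexa-2,5-diene-1,4-dione | OC1=C(c2c[nH]c3ccccc23)C(=O)C(O)=C(c2c[nH]c3c(CC=C(C)C)cccc23)C1=O
F2 | step 3 | 2,3,5-trichloro-6-(1H-indol-3-yl)cyclohexa-2,5-diene-1,4-dione | O=C1C(Cl)=C(Cl)C(=O)C(Cl)=C1c1c[nH]c2ccccc12
F3 | step 1 | 7-(4,4,5,5-tetramethyl-1,3,2-dioxaborolan-2-yl)-1H-indole | CC1(C)OB(OC1(C)C)c1cccc2cc[nH]c12
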